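(The readings are simulated with made-up constants.)

In a closed flask substrate is conserved, so the solid substrate charged must equal the sum of what it has become, and you can reckon with that sum.

the same everywhere: gas phase 0.92 mM (held)
- dawn: solid substrate 0.024 M; protic impurity 0.0080 M; run made earlier
- summer: solid substrate 0.024 M; protic impurity 0.018 M; run made earlier
- midnight: solid substrate 0.012 M; protic impurity 0.012 M; run made earlier
- flask: solid substrate 0.024 M; protic impurity 0.0120 M; time 25 min

| run | time / min | target / % | crystals / % |
|---|---|---|---|
| dawn | 2.00 | 0.9 | 0 |
| dawn | 4.00 | 3.5 | 0 |
| dawn | 6.00 | 6.3 | 0 |
| dawn | 8.00 | 9.2 | 0 |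
| dawn | 10.0 | 12.7 | 0 |
| dawn | 12.0 | 16.0 | 0 |
| dawn | 15.0 | 22.0 | 3.7 |
| summer | 0.833 | 0.4 | 0 |
| summer | 2.50 | 2.1 | 0.5 |
| summer | 4.00 | 3.1 | 0.1 |
| summer | 6.00 | 3.4 | 0.6 |
| summer | 10.0 | 7.6 | 0 |
| summer | 12.0 | 10.0 | 0.1 |
| summer | 15.0 | 14.0 | 0.5 |
| midnight | 1.33 | 2.0 | 0 |
| midnight | 2.50 | 3.8 | 0.5 |
| midnight | 4.00 | 6.1 | 0.1 |
| midnight | 8.00 | 14.4 | 0 |
| midnight | 15.0 | 15.3 | 0 |

(scatter of a reading: 0.5 percentage points)

- amounts and yields of target count crystals too
- given per volume of solution although it is solid: solid substrate, crystals
- the numbers in the tables scatter by 0.5 percentage points (one standard deviation)
- at the start none of the solid substrate is in solution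
- at the start none of the gas phase is in solution

- elm: doubling the transfer coefficient of the gas phase, all else as stated
- ash: doubling the saturation concentration of gas phase, all else as stated
- cedar: doubling the dissolution coefficient of the solid substrate, all else as stated
- birch: doubling the solubility of the solid substrate, all else as stated

- how much target and crystals together there is at 25 min, in percent of the solid substrate charged
- the change that raises the amount of target and crystals together at 25 min, in percent of the solid substrate charged most ("none" if none brings more than 2 percentage points) (elm / ash / cedar / birch / none)
- amount of target and crystals together at 25 min, in percent of the solid substrate charged, after elm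

Suppose dissolved substrate meets gas and impurity, each step pseudo-first-order in it. Its concentration then cancels from the selectivity, and target grows with ln([impurity charged]/[impurity left]).

First try: target and quenched substrate are the two sinks. Midnight's last reading, with equal charges, then means impurity left equals target, and target per unit of that logarithm is 0.978 mM. But summer would then have consumed 20.8 mM by 15.0 min, while dawn, with the same solid, had consumed at most 13.3 mM. That mismatch suggests a further sink.

So let h be the [impurity] at which quenching equals every other take. Rate then goes as 1/(h + [impurity]). Dawn's late readings stand 1.60 times summer's, which reads h as 8.54 mM. You may object that impurity falls meanwhile, and it does, so this is a rough reading.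

The balance becomes: charge = h × logarithm + impurity consumed. At midnight it holds with about half the impurity left, so the target made per unit of logarithm, the yield constant 2.65 mM, follows. For the flask the balance gives a logarithm of 1.65, hence 18.2 %. That constant should follow [dissolved gas]. Dawn's early lag lasts about 2.00 min. If that were gas filling the solution, supply would be about 0.460 mM/min, close to dawn's late rate of 0.480 mM/min, so the lag can't tell me that elm is useless. But ash doubles that same supply and raises the saturation as well, so I expect most from ash.

The forecast differs: 37 %, elm, and 46 % after elm, on the ground that “the impurity is used up stoichiometrically”.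

The flask gives 21.7 %. Ash gains most, 11 percentage points, and elm gives 22.5 %. In the flask [dissolved gas] stands at 93.7 % of saturation at 2.50 min, and the slowness of gas transfer is not what holds the yield down.

    starting material + dissolved gas → target (k = 4.30 /M/s)
    solid substrate ⇌ starting material, rate k2*(cs2 - [starting material]) while solid is left; crystals form when [starting material] > cs2 (solubility = 13.0 mM, k = 0.00230 /s)
    gas phase ⇌ dissolved gas, rate k3*(csat - [dissolved gas]) (kL = 0.0580 /s)
    starting material + protic impurity → quenched substrate (k = 2.10 /M/s)
    starting material → side product (k = 0.00500 /s)
    crystals ⇌ target, rate k6*(cs6 - [target]) while solid is left; crystals form when [target] > cs6 (solubility = 3.90 mM, k = 0.0140 /s)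

Two drains act together: the run without the side product step gives 46.8 %, and the run without quenching gives 39.9 %. With 4.6 % of the impurity left, my constant gives 34.0 %, more than the flask. The flask's own end puts the constant at 1.69 mM.

In the neighbour flask, charged with 0.020 M of impurity and ending with 17 % left, that constant gives 12.6 %. The computed neighbour gives 13.0 %.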